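**Retrosynthetic overview**
- The target ⇒ its tri-O-benzyl ether, with one global debenzylation last. Neither ring is built: the pyridone is carried as a 2,4-bis(benzyloxy)pyridine from 5-bromo-2,4-dichloropyridine, and the phenol ring arrives by Suzuki coupling.
- Side-chain C5–C6 bond ⇒ primary alkylzinc + (E)-2-bromobut-2-ene (Negishi coupling; the alkene geometry is bought).
- CH2I ⇐ CO2H of a keto acid (borane reduction, then Appel iodination).
- Key disconnection: keto acid ⇒ meso-2,4-dimethylglutaric anhydride + pyridin-3-ylzinc. One catalytic enantioselective ring-opening cross-coupling makes the pyridine–acyl bond and turns the meso pair of methyl centres into the (2S,4R) array.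
- The only ring event is this anhydride opening; order of assembly: pyridine core → aryl group → acyl chain → alkene → deprotection.

Assumption: meso-2,4-dimethylglutaric anhydride and (E)-2-bromobut-2-ene are bought as single isomers, and the (S)-ligand written in step 3 is assumed to direct attack to the carbonyl next to the (S)-configured carbon; if the first run shows the opposite sense, the (R)-ligand is used.

**Step 1**
Reactants: 1 5-bromo-2,4-dichloropyridine; 2 benzyl alcohol (2.4 equiv)
Product: 4 2,4-bis(benzyloxy)-5-bromopyridine, via 4-(benzyloxy)-5-bromo-2-chloropyridine 3 (not isolated)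
Conditions: NaH, DMF, 0 → 90 °C
Reagents that add atoms: none
Why: Twofold SNAr by sodium benzyl oxide, the 4-chloride reacting first and the 2-chloride on heating (both activated by the ring nitrogen), while the 5-bromide, meta to nitrogen, is not activated and is kept for step 2.

**Step 2**
Reactants: 4 2,4-bis(benzyloxy)-5-bromopyridine; 5 [4-(benzyloxy)phenyl]boronic acid
Product: 6 2,4-bis(benzyloxy)-5-[4-(benzyloxy)phenyl]pyridine
Conditions: Pd(dppf)Cl2 (3 mol %), K2CO3, 1,4-dioxane/H2O, 90 °C
Reagents that add atoms: none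
Why: Suzuki–Miyaura coupling at the only C–Br bond (zerovalent palladium inserts there), with benzyl ethers and the pyridine inert and no stereocentre involved.

**Step 3**
Reactants: 6 2,4-bis(benzyloxy)-5-[4-(benzyloxy)phenyl]pyridine; 7 meso-2,4-dimethylglutaric anhydride, (3R,5S)-3,5-dimethyloxane-2,6-dione (1.5 equiv)
Product: 10 (2R,4S)-5-{2,4-bis(benzyloxy)-5-[4-(benzyloxy)phenyl]pyridin-3-yl}-2,4-dimethyl-5-oxopentanoic acid, via pyridin-3-yllithium 8 (not isolated), via pyridin-3-ylzinc chloride 9 (not isolated)
Conditions: LiTMP, THF, −78 °C; ZnCl2, −78 °C → rt; then 7, [RhCl(cod)]2 (5 mol %), (S)-t-BuPHOX (10 mol %), THF, 50 °C; aq. citric acid work-up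
Reagents that add atoms: none
Why: Proposed new method: directed ortho-lithiation at C3 (the only C–H flanked by two alkoxy groups; hindered amide base at −78 °C to avoid benzylic deprotonation) and Li-to-Zn exchange are standard, and the new part is the desymmetrising acyl cross-coupling, in which monovalent rhodium carrying the chiral P,N ligand inserts into one of the two enantiotopic C(=O)–O bonds of the meso anhydride (at C6, next to the S-configured C5), the arylzinc transmetalates and reductive elimination gives the aryl ketone without touching either CH(CH3) centre, so both stereocentres of the target are inherited from the meso substrate and only their differentiation is catalyst-controlled; the closest known reaction type is the rhodium/phosphinooxazoline-catalysed enantioselective ring-opening of this same anhydride with alkylzinc reagents and the rhodium- or palladium-catalysed arylation of meso succinic anhydrides with arylzinc reagents (Negishi-type anhydride coupling), here extended to a di-ortho-alkoxy heteroarylzinc.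

**Step 4**
Reactants: 10 (2R,4S)-5-{2,4-bis(benzyloxy)-5-[4-(benzyloxy)phenyl]pyridin-3-yl}-2,4-dimethyl-5-oxopentanoic acid
Product: 11 (2S,4R)-1-{2,4-bis(benzyloxy)-5-[4-(benzyloxy)phenyl]pyridin-3-yl}-5-hydroxy-2,4-dimethylpentan-1-one
Conditions: BH3·THF (1.3 equiv), THF, 0 °C; then MeOH, aq. NaHCO3
Reagents that add atoms: none
Why: Chemoselective borane reduction, the carboxylic acid reacting through its acyloxyborane much faster than the hindered, twisted di-ortho-alkoxy aryl ketone; no alkene is present yet and neither stereocentre is touched.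

**Step 5**
Reactants: 11 (2S,4R)-1-{2,4-bis(benzyloxy)-5-[4-(benzyloxy)phenyl]pyridin-3-yl}-5-hydroxy-2,4-dimethylpentan-1-one
Product: 12 (2S,4R)-1-{2,4-bis(benzyloxy)-5-[4-(benzyloxy)phenyl]pyridin-3-yl}-5-iodo-2,4-dimethylpentan-1-one
Conditions: I2, PPh3, imidazole, CH2Cl2, 0 °C → rt
Reagents that add atoms: iodine, II
Why: Appel-type iodination by SN2 displacement of the primary alkoxyphosphonium, neutral enough to leave the α-keto stereocentre and the benzyl ethers untouched.

**Step 6**
Reactants: 12 (2S,4R)-1-{2,4-bis(benzyloxy)-5-[4-(benzyloxy)phenyl]pyridin-3-yl}-5-iodo-2,4-dimethylpentan-1-one; 13 (E)-2-bromobut-2-ene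
Product: 15 (2S,4R,6E)-1-{2,4-bis(benzyloxy)-5-[4-(benzyloxy)phenyl]pyridin-3-yl}-2,4,6-trimethyloct-6-en-1-one, via alkylzinc iodide 14 (not isolated)
Conditions: Zn dust, LiCl, THF, 40 °C; then 13, Pd(OAc)2 (2 mol %), SPhos (4 mol %), THF, rt → 40 °C
Reagents that add atoms: none
Why: LiCl-promoted zinc insertion into the primary C–I bond tolerates the hindered ketone, and the Negishi sp3–sp2 coupling with the alkenyl bromide proceeds with retention of alkene geometry, so the 6E configuration is bought with 13 and the mild alkylzinc does not enolise C2.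

**Step 7**
Reactants: 15 (2S,4R,6E)-1-{2,4-bis(benzyloxy)-5-[4-(benzyloxy)phenyl]pyridin-3-yl}-2,4,6-trimethyloct-6-en-1-one
Product: 16 4-hydroxy-5-(4-hydroxyphenyl)-3-[(2S,4R,6E)-2,4,6-trimethyloct-6-enoyl]pyridin-2(1H)-one
Conditions: BCl3 (8 equiv), pentamethylbenzene (10 equiv), CH2Cl2, −78 °C; then MeOH, pH 4 buffer
Reagents that add atoms: none
Why: Lewis-acid debenzylation with BCl3 and pentamethylbenzene as a non-basic cation scavenger cleaves all three benzyl ethers at −78 °C, the benzyl cations being taken up by Friedel–Crafts alkylation of the scavenger instead of the trisubstituted alkene, and the freed 2-hydroxypyridine tautomerises to the 2-pyridone without change at C2 or C4 of the chain.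

**Compound list**
1 | 5-bromo-2,4-dichloropyridine | Clc1cc(Cl)c(Br)cn1 | starting material
2 | benzyl alcohol | OCc1ccccc1 | starting material
3 | 4-(benzyloxy)-5-bromo-2-chloropyridine | Clc1cc(OCc2ccccc2)c(Br)cn1 | intermediate
4 | 2,4-bis(benzyloxy)-5-bromopyridine | c1ccccc1COc1cc(OCc2ccccc2)c(Br)cn1 | intermediate
5 | [4-(benzyloxy)phenyl]boronic acid | OB(O)c1ccc(OCc2ccccc2)cc1 | starting material
6 | 2,4-bis(benzyloxy)-5-[4-(benzyloxy)phenyl]pyridine | c1ccccc1COc1cc(OCc2ccccc2)c(cn1)-c1ccc(OCc2ccccc2)cc1 | intermediate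
7 | meso-2,4-dimethylglutaric anhydride, (3R,5S)-3,5-dimethyloxane-2,6-dione (cis) | C[C@@H]1C[C@H](C)C(=O)OC1=O | starting material
8 | {2,4-bis(benzyloxy)-5-[4-(benzyloxy)phenyl]pyridin-3-yl}lithium | [Li]c1c(OCc2ccccc2)ncc(-c2ccc(OCc3ccccc3)cc2)c1OCc1ccccc1 | intermediate
9 | {2,4-bis(benzyloxy)-5-[4-(benzyloxy)phenyl]pyridin-3-yl}zinc chloride | Cl[Zn]c1c(OCc2ccccc2)ncc(-c2ccc(OCc3ccccc3)cc2)c1OCc1ccccc1 | intermediate
10 | (2R,4S)-5-{2,4-bis(benzyloxy)-5-[4-(benzyloxy)phenyl]pyridin-3-yl}-2,4-dimethyl-5-oxopentanoic acid | OC(=O)[C@H](C)C[C@H](C)C(=O)c1c(OCc2ccccc2)ncc(-c2ccc(OCc3ccccc3)cc2)c1OCc1ccccc1 | intermediate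
11 | (2S,4R)-1-{2,4-bis(benzyloxy)-5-[4-(benzyloxy)phenyl]pyridin-3-yl}-5-hydroxy-2,4-dimethylpentan-1-one | OC[C@H](C)C[C@H](C)C(=O)c1c(OCc2ccccc2)ncc(-c2ccc(OCc3ccccc3)cc2)c1OCc1ccccc1 | intermediate
12 | (2S,4R)-1-{2,4-bis(benzyloxy)-5-[4-(benzyloxy)phenyl]pyridin-3-yl}-5-iodo-2,4-dimethylpentan-1-one | IC[C@H](C)C[C@H](C)C(=O)c1c(OCc2ccccc2)ncc(-c2ccc(OCc3ccccc3)cc2)c1OCc1ccccc1 | intermediate
13 | (E)-2-bromobut-2-ene (methyl groups cis) | C/C=C(\C)Br | starting material
14 | [(2R,4S)-5-{2,4-bis(benzyloxy)-5-[4-(benzyloxy)phenyl]pyridin-3-yl}-2,4-dimethyl-5-oxopentyl]zinc iodide | I[Zn]C[C@H](C)C[C@H](C)C(=O)c1c(OCc2ccccc2)ncc(-c2ccc(OCc3ccccc3)cc2)c1OCc1ccccc1 | intermediate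
15 | (2S,4R,6E)-1-{2,4-bis(benzyloxy)-5-[4-(benzyloxy)phenyl]pyridin-3-yl}-2,4,6-trimethyloct-6-en-1-one | C/C=C(\C)C[C@H](C)C[C@H](C)C(=O)c1c(OCc2ccccc2)ncc(-c2ccc(OCc3ccccc3)cc2)c1OCc1ccccc1 | intermediate
16 | 4-hydroxy-5-(4-hydroxyphenyl)-3-[(2S,4R,6E)-2,4,6-trimethyloct-6-enoyl]pyridin-2(1H)-one | C/C=C(\C)C[C@H](C)C[C@H](C)C(=O)c1c(O)c(-c2ccc(O)cc2)c[nH]c1=O | target

**Count**
Total steps: 7. Longest linear sequence: 7 (1 → 4 → 6 → 10 → 11 → 12 → 15 → 16).

**Steps most likely to fail, with fallbacks**

Step 3 is the riskiest. The hindered heteroarylzinc may transmetalate slowly, and both the level and the sense of enantioselection are untested. The fallback sets out from 7 (and uses 8, made from 6 as in step 3 but without zinc) and comes back at 11. Anhydride 7 is opened with methanol under quinidine or quinine control (toluene, −55 °C), whichever alkaloid delivers attack at the same carbonyl, to give the hemiester (2R,4S)-5-methoxy-2,4-dimethyl-5-oxopentanoic acid F1. BH3·SMe2 reduces the free acid to methyl (2S,4R)-5-hydroxy-2,4-dimethylpentanoate F2, which closes under catalytic TsOH to the lactone (3S,5R)-3,5-dimethyloxan-2-one F3. Addition of 8 to F3 at −78 °C stops at the hindered lactolate and gives hydroxy ketone 11 on work-up, replacing steps 3 and 4; the route continues with step 5.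

Step 6 may fail through sluggish or unclean zinc insertion next to the ketone, or through β-hydride loss in the coupling. The fallback sets out from 12 and 13 and comes back at 15, with the polarity of the partners reversed. Bromide 13 is treated with t-BuLi (2 equiv, −78 °C) to give (Z)-but-2-en-2-yllithium F4 (methyl groups still cis; the descriptor changes only because lithium ranks below carbon). ZnCl2 converts it into (E)-but-2-en-2-ylzinc chloride F5. This is coupled with the intact alkyl iodide 12 under Pd2(dba)3/tricyclopentylphosphine/N-methylimidazole in THF/NMP at 80 °C (Negishi coupling of an unactivated primary alkyl electrophile), giving 15 without an organozinc being made beside the ketone.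

Step 7 may fail through HCl or cation addition to the trisubstituted alkene, or through incomplete cleavage of a boron-chelated intermediate. The fallback sets out from 15 and comes back at 16 in two mechanistically different stages. LiCl in DMF at 90 °C removes only the two activated pyridyl benzyl ethers (lactim and vinylogous-ester type) by SN2 attack of chloride at the benzylic carbons, giving 5-[4-(benzyloxy)phenyl]-4-hydroxy-3-[(2S,4R,6E)-2,4,6-trimethyloct-6-enoyl]pyridin-2(1H)-one F6. The remaining aryl benzyl ether is then cleaved by transfer hydrogenolysis (10% Pd/C, 1,4-cyclohexadiene, EtOH, rt), stopped as soon as F6 is consumed, because O-benzyl hydrogenolysis is much faster than saturation of a trisubstituted alkene; this gives 16.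

**Further compounds**
F1 | step 3 | (2R,4S)-5-methoxy-2,4-dimethyl-5-oxopentanoic acid | OC(=O)[C@H](C)C[C@H](C)C(=O)OC
F2 | step 3 | methyl (2S,4R)-5-hydroxy-2,4-dimethylpentanoate | OC[C@H](C)C[C@H](C)C(=O)OC
F3 | step 3 | (3S,5R)-3,5-dimethyloxan-2-one | C1[C@H](C)C[C@H](C)C(=O)O1
F4 | step 6 | (Z)-but-2-en-2-yllithium | C/C=C(\C)[Li]
F5 | step 6 | (E)-but-2-en-2-ylzinc chloride | C/C=C(\C)[Zn]Cl
F6 | step 7 | 5-[4-(benzyloxy)phenyl]-4-hydroxy-3-[(2S,4R,6E)-2,4,6-trimethyloct-6-enoyl]pyridin-2(1H)-one | C/C=C(\C)C[C@H](C)C[C@H](C)C(=O)c1c(O)c(-c2ccc(OCc3ccccc3)cc2)c[nH]c1=O
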